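**Assumption:** the target is taken exactly as drawn, i.e. (2E,6E,10S)-acid carrying a (2S,7R)-bicycle. This 2/10 pair corresponds to anti O,O-addition across a (2Z)-alkene, so a (2Z,6E)-farnesyl unit is built; an (E,E)-farnesyl unit would give the C10 epimer.

**Retrosynthetic overview**
- Acid ⇐ enal ⇐ cross-metathesis of the terminal isopropylidene with methacrolein (last C–C bond).
- Dihydrofuran ring (the second and last ring formed) ⇐ O1–C2 bond: hydroxyl-directed asymmetric epoxidation of the (2Z)-alkene, then 5-exo opening by the ring carbonyl oxygen of an α′-hydroxy methyl vinylogous ester. This one event sets C2 and the carbinol carbon, and places the ring oxygen next to the C7 hydroxyl.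
- C7–OH ⇐ asymmetric α′-hydroxylation of the 2-alkyl-3-methoxy-enone; the carbocycle is bought as 1,5-dimethoxycyclohexa-1,4-diene and C-alkylated.
- (2Z,6E)-Farnesyl bromide ⇐ (E)-geranylacetone via the ynoate and syn-methylcupration.

**Step 1**
Reactants: 1 (5E)-6,10-dimethylundeca-5,9-dien-2-one ((E)-geranylacetone)
Product: 5 methyl (6E)-7,11-dimethyldodeca-6,10-dien-2-ynoate, via lithium enolate C13H21LiO 2 (not isolated), via enol diethyl phosphate 3 (not isolated), via lithium acetylide C13H19Li 4 (not isolated)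
Conditions: LiN(i-Pr)2, THF, −78 °C; ClP(O)(OEt)2; LiN(i-Pr)2 (2.3 equiv), −78 °C → rt; ClCO2Me, −78 °C → rt
Reagents that add atoms: methyl chloroformate, COC(=O)Cl
Why: The kinetic methyl-side enolate is trapped as its enol phosphate, LiN(i-Pr)2 eliminates this to the acetylide (Negishi methyl ketone-to-alkyne sequence), and the acetylide is acylated; no stereocentre is formed and the (E)-alkene is untouched.

**Step 2**
Reactants: 5 methyl (6E)-7,11-dimethyldodeca-6,10-dien-2-ynoate
Product: 7 methyl (2Z,6E)-3,7,11-trimethyldodeca-2,6,10-trienoate, via cuprate Li[Cu(CH3)(C16H25O2)] 6 (not isolated)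
Conditions: Me2CuLi, THF, −78 °C; aq. NH4Cl, −78 °C → rt
Reagents that add atoms: lithium dimethylcuprate (Me2CuLi), [Li+].C[Cu-]C
Why: Cuprate conjugate addition to an ynoate is a syn carbocupration (Corey–Katzenellenbogen), so with a cold quench the new methyl ends up trans to the ester and the chain cis, i.e. the (2Z)-alkene.

**Step 3**
Reactants: 7 methyl (2Z,6E)-3,7,11-trimethyldodeca-2,6,10-trienoate
Product: 8 (2Z,6E)-3,7,11-trimethyldodeca-2,6,10-trien-1-ol
Conditions: i-Bu2AlH, CH2Cl2, −78 → 0 °C; aq. KNaC4H4O6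
Reagents that add atoms: none
Why: Hydride 1,2-reduction of the conjugated ester gives the allylic alcohol without touching or isomerising the alkenes.

**Step 4**
Reactants: 8 (2Z,6E)-3,7,11-trimethyldodeca-2,6,10-trien-1-ol
Product: 9 (2Z,6E)-1-bromo-3,7,11-trimethyldodeca-2,6,10-triene
Conditions: PBr3, Et2O, −10 °C (used crude)
Reagents that add atoms: phosphorus tribromide, BrP(Br)Br
Why: SN2 bromination of the primary allylic alcohol at low temperature keeps the (2Z) geometry, as in the nerol to neryl bromide conversion.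

**Step 5**
Reactants: 10 1,5-dimethoxycyclohexa-1,4-diene; 9 (2Z,6E)-1-bromo-3,7,11-trimethyldodeca-2,6,10-triene
Product: 13 3-methoxy-2-[(2Z,6E)-3,7,11-trimethyldodeca-2,6,10-trien-1-yl]cyclohex-2-en-1-one, via 6-lithio-1,5-dimethoxycyclohexa-1,4-diene 11 (not isolated), via 6-alkyl-1,5-dimethoxycyclohexa-1,4-diene 12 (not isolated)
Conditions: t-BuLi, THF–DMPU, −78 °C; 9, −78 → −20 °C; then 0.5 M HCl, THF, 0 °C
Reagents that add atoms: water, O
Why: t-BuLi removes the proton between the two enol ether carbons, the pentadienyl anion is alkylated at its central carbon (Piers alkylation, C-alkylation only), and dilute acid hydrolyses one enol ether and conjugates the other to give the 2-alkyl vinylogous ester directly.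

**Step 6**
Reactants: 13 3-methoxy-2-[(2Z,6E)-3,7,11-trimethyldodeca-2,6,10-trien-1-yl]cyclohex-2-en-1-one
Product: 15 (6R)-6-hydroxy-3-methoxy-2-[(2Z,6E)-3,7,11-trimethyldodeca-2,6,10-trien-1-yl]cyclohex-2-en-1-one, via lithium dienolate C22H33LiO2 14 (not isolated)
Conditions: LiN(i-Pr)2, THF, −78 °C; then (+)-[(8,8-dichlorocamphoryl)sulfonyl]oxaziridine, −78 °C; aq. NH4Cl
Reagents that add atoms: [(8,8-dichlorocamphoryl)sulfonyl]oxaziridine, CC1(C)C2CCC13CS(=O)(=O)N4OC34C2(Cl)Cl
Why: LiN(i-Pr)2 forms the kinetic cross-conjugated α′-enolate of the vinylogous ester, and the camphor-derived N-sulfonyloxaziridine transfers oxygen to one enolate face (Davis asymmetric enolate hydroxylation), setting C6 as R (the later C7).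

**Step 7**
Reactants: 15 (6R)-6-hydroxy-3-methoxy-2-[(2Z,6E)-3,7,11-trimethyldodeca-2,6,10-trien-1-yl]cyclohex-2-en-1-one
Product: 18 (2S,7R)-7-hydroxy-2-[(2S,5E)-2-hydroxy-6,10-dimethylundeca-5,9-dien-2-yl]-2,3,6,7-tetrahydro-1-benzofuran-4(5H)-one, via cis-epoxide 16 (not isolated), via oxocarbenium zwitterion 17 (not isolated)
Conditions: Hf(Ot-Bu)4 (10 mol%), trans-N,N′-dihydroxy-N,N′-bis(2,2-diphenylacetyl)cyclohexane-1,2-diamine (12 mol%, enantiomer that gives the (2′R,3′S)-epoxide), PhC(CH3)2OOH, DMPU, 4 Å MS, toluene, 0 °C → rt; then pH 7 buffer (H2O), rt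
Reagents that add atoms: cumene hydroperoxide, CC(C)(OO)c1ccccc1; water, O
Why: Proposed new method: the C6 alkoxide binds the tetravalent hafnium–bishydroxamate alkylperoxide and the adjacent ring carbonyl oxygen holds it over C2′, so oxygen goes only to the nearest (Z)-alkene, on the face chosen by the ligand, giving the cis (2′R,3′S)-epoxide 16; the same electron-rich vinylogous-ester carbonyl oxygen then opens the metal-bound epoxide 5-exo at the less substituted C2′ with inversion (C2 becomes S, the carbinol stays S, the ring oxygen lands next to C7–OH), and water hydrolyses the methyl oxocarbenium 17 to the ketone; the closest known reactions are the hafnium/zirconium–bishydroxamic acid epoxidation of homoallylic and bishomoallylic alcohols and the epoxidation–cyclisation of bishomoallylic alcohols to tetrahydrofurans, neither shown for an α-hydroxy ketone anchor or with a vinylogous ester carbonyl as the ring-closing nucleophile.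

**Step 8**
Reactants: 18 (2S,7R)-7-hydroxy-2-[(2S,5E)-2-hydroxy-6,10-dimethylundeca-5,9-dien-2-yl]-2,3,6,7-tetrahydro-1-benzofuran-4(5H)-one; 19 2-methylprop-2-enal (methacrolein)
Product: 20 (2E,6E,10S)-10-hydroxy-10-[(2S,7R)-7-hydroxy-4-oxo-2,3,4,5,6,7-hexahydro-1-benzofuran-2-yl]-2,6-dimethylundeca-2,6-dienal
Conditions: 19 (15 equiv), RuCl2(H2IMes)(=CH-C6H4-2-O-i-Pr) (second-generation Hoveyda–Grubbs catalyst, 5 mol%), CH2Cl2, 40 °C
Reagents that add atoms: none
Why: In this cross-metathesis the ruthenium carbene engages only the terminal isopropylidene (the internal trisubstituted alkene is inert), isobutene is lost and the thermodynamically favoured (E)-enal forms.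

**Step 9**
Reactants: 20 (2E,6E,10S)-10-hydroxy-10-[(2S,7R)-7-hydroxy-4-oxo-2,3,4,5,6,7-hexahydro-1-benzofuran-2-yl]-2,6-dimethylundeca-2,6-dienal
Product: 21 (2E,6E,10S)-10-hydroxy-10-[(2S,7R)-7-hydroxy-4-oxo-2,3,4,5,6,7-hexahydro-1-benzofuran-2-yl]-2,6-dimethylundeca-2,6-dienoic acid
Conditions: NaClO2, NaH2PO4, 2-methylbut-2-ene, t-BuOH–H2O, 0 °C → rt
Reagents that add atoms: sodium chlorite, [Na+].[O-]Cl=O
Why: Pinnick oxidation turns the enal into the acid under buffered conditions with an alkene scavenger for hypochlorite, leaving the alcohols, the alkenes and the vinylogous ester intact; no stereocentre is touched.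

**Compound list**
1 | (5E)-6,10-dimethylundeca-5,9-dien-2-one | CC(=O)CC/C=C(\C)CCC=C(C)C | starting material
2 | lithium (5E)-6,10-dimethylundeca-1,5,9-trien-2-olate | C=C(O[Li])CC/C=C(\C)CCC=C(C)C | intermediate (not isolated)
3 | diethyl (5E)-6,10-dimethylundeca-1,5,9-trien-2-yl phosphate | C=C(OP(=O)(OCC)OCC)CC/C=C(\C)CCC=C(C)C | intermediate (not isolated)
4 | lithium (5E)-6,10-dimethylundeca-5,9-dien-1-yn-1-ide | [Li]C#CCC/C=C(\C)CCC=C(C)C | intermediate (not isolated)
5 | methyl (6E)-7,11-dimethyldodeca-6,10-dien-2-ynoate | COC(=O)C#CCC/C=C(\C)CCC=C(C)C | intermediate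
6 | lithium [(1E,5E)-1-(methoxycarbonyl)-2,6,10-trimethylundeca-1,5,9-trien-1-yl](methyl)cuprate | COC(=O)/C([Cu-]C)=C(/C)CC/C=C(\C)CCC=C(C)C.[Li+] | intermediate (not isolated)
7 | methyl (2Z,6E)-3,7,11-trimethyldodeca-2,6,10-trienoate | COC(=O)/C=C(/C)CC/C=C(\C)CCC=C(C)C | intermediate
8 | (2Z,6E)-3,7,11-trimethyldodeca-2,6,10-trien-1-ol | OC/C=C(/C)CC/C=C(\C)CCC=C(C)C | intermediate
9 | (2Z,6E)-1-bromo-3,7,11-trimethyldodeca-2,6,10-triene | BrC/C=C(/C)CC/C=C(\C)CCC=C(C)C | intermediate
10 | 1,5-dimethoxycyclohexa-1,4-diene | COC1=CCC=C(OC)C1 | starting material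
11 | 6-lithio-1,5-dimethoxycyclohexa-1,4-diene | COC1=CCC=C(OC)C1[Li] | intermediate (not isolated)
12 | 1,5-dimethoxy-6-[(2Z,6E)-3,7,11-trimethyldodeca-2,6,10-trien-1-yl]cyclohexa-1,4-diene | COC1=CCC=C(OC)C1C/C=C(/C)CC/C=C(\C)CCC=C(C)C | intermediate (not isolated)
13 | 3-methoxy-2-[(2Z,6E)-3,7,11-trimethyldodeca-2,6,10-trien-1-yl]cyclohex-2-en-1-one | COC1=C(C/C=C(/C)CC/C=C(\C)CCC=C(C)C)C(=O)CCC1 | intermediate
14 | lithium 4-methoxy-3-[(2Z,6E)-3,7,11-trimethyldodeca-2,6,10-trien-1-yl]cyclohexa-1,3-dien-2-olate | COC1=C(C/C=C(/C)CC/C=C(\C)CCC=C(C)C)C(O[Li])=CCC1 | intermediate (not isolated)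
15 | (6R)-6-hydroxy-3-methoxy-2-[(2Z,6E)-3,7,11-trimethyldodeca-2,6,10-trien-1-yl]cyclohex-2-en-1-one | COC1=C(C/C=C(/C)CC/C=C(\C)CCC=C(C)C)C(=O)[C@H](O)CC1 | intermediate
16 | (6R)-6-hydroxy-3-methoxy-2-({(2R,3S)-3-[(3E)-4,8-dimethylnona-3,7-dien-1-yl]-3-methyloxiran-2-yl}methyl)cyclohex-2-en-1-one | COC1=C(C[C@H]2O[C@@]2(C)CC/C=C(\C)CCC=C(C)C)C(=O)[C@H](O)CC1 | intermediate (not isolated)
17 | [(2S,7R)-7-hydroxy-2-[(2S,5E)-6,10-dimethyl-2-oxidoundeca-5,9-dien-2-yl]-2,3,6,7-tetrahydro-1-benzofuran-4(5H)-ylidene](methyl)oxonium (zwitterion, alkoxide held on hafnium) | C/C(=C\CC[C@](C)([O-])[C@@H]1CC2=C(O1)[C@H](O)CCC2=[O+]C)CCC=C(C)C | intermediate (not isolated)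
18 | (2S,7R)-7-hydroxy-2-[(2S,5E)-2-hydroxy-6,10-dimethylundeca-5,9-dien-2-yl]-2,3,6,7-tetrahydro-1-benzofuran-4(5H)-one | C/C(=C\CC[C@](C)(O)[C@@H]1CC2=C(O1)[C@H](O)CCC2=O)CCC=C(C)C | intermediate
19 | 2-methylprop-2-enal | CC(=C)C=O | starting material
20 | (2E,6E,10S)-10-hydroxy-10-[(2S,7R)-7-hydroxy-4-oxo-2,3,4,5,6,7-hexahydro-1-benzofuran-2-yl]-2,6-dimethylundeca-2,6-dienal | C/C(=C\CC[C@](C)(O)[C@@H]1CC2=C(O1)[C@H](O)CCC2=O)CC/C=C(\C)C=O | intermediate
21 | (2E,6E,10S)-10-hydroxy-10-[(2S,7R)-7-hydroxy-4-oxo-2,3,4,5,6,7-hexahydro-1-benzofuran-2-yl]-2,6-dimethylundeca-2,6-dienoic acid | C/C(=C\CC[C@](C)(O)[C@@H]1CC2=C(O1)[C@H](O)CCC2=O)CC/C=C(\C)C(=O)O | target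

**Totals and risks**

Total steps: 9. Longest linear sequence: 9 (steps 1 to 9; 10 and 19 are bought). C7 and the C2/carbinol pair are set by two independent reagent-controlled steps, so the minor enantiomer from either step becomes a diastereomer of 18 and is removed by chromatography there.

Step 7 (the proposed new step) is the most likely to fail. The C6 alkoxide is one atom further from the alkene than in a bishomoallylic alcohol, the carbonyl oxygen could open the epoxide 6-endo at the tertiary carbon, and the facial sense of the ligand on this substrate has to be established (the enantiomer that furnishes 16 is the one used). The fallback uses known chemistry, sets out from 15 and comes back at 18. All three trisubstituted alkenes of 15 are epoxidised with the D-fructose-derived Shi ketone and KHSO5 (K2CO3 buffer, 0 °C); this places R at every CH carbon and therefore gives the needed cis (2′R,3′S)-epoxide next to the ring in the tris-epoxide F1. Pyridinium p-toluenesulfonate in wet CH2Cl2 then lets the ring carbonyl open only the epoxide it can reach (5-exo, loss of methanol), giving the bis-epoxy bicycle F2. CH3ReO3 with PPh3 removes the two remote epoxide oxygens with retention of alkene geometry and returns 18.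

Step 6 is the second risk. Oxaziridine hydroxylation of a cyclic enolate that gives a secondary carbinol can give only moderate enantiomeric excess, and the sense for this enolate is assigned by analogy (the (−)-reagent is used if it proves opposite). The fallback sets out from 13 and comes back at 15. The enolate of 13 is hydroxylated with racemic 2-(phenylsulfonyl)-3-phenyloxaziridine to the racemic ketol, i.e. 15 together with its (6S)-enantiomer F3. Burkholderia cepacia lipase and vinyl acetate acetylate the (R)-alcohol selectively (Kazlauskas selectivity) to the (6R)-acetate F4, which is separated from F3 and cleaved with K2CO3 in methanol at 0 °C to give 15.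

Step 5 is the third risk. The pentadienyl anion may be alkylated partly at a terminal carbon or by SN2′, and the acid treatment must stop at the vinylogous ester. The fallback sets out from 9 and comes back at 13. Cyclohexane-1,3-dione is C-alkylated with 9 (KOH, H2O, rt) to the 2-alkyl dione F5, and (CH3)3SiCHN2 in methanol–toluene O-methylates its enol to give 13.

**Further compounds**
F1 | step 7 | (6R)-6-hydroxy-3-methoxy-2-({(2R,3S)-3-methyl-3-[2-((2R,3R)-3-methyl-3-{2-[(2R)-3,3-dimethyloxiran-2-yl]ethyl}oxiran-2-yl)ethyl]oxiran-2-yl}methyl)cyclohex-2-en-1-one | COC1=C(C[C@H]2O[C@@]2(C)CC[C@H]3O[C@]3(C)CC[C@H]4OC4(C)C)C(=O)[C@H](O)CC1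
F2 | step 7 | (2S,7R)-7-hydroxy-2-[(2S)-2-hydroxy-4-((2R,3R)-3-methyl-3-{2-[(2R)-3,3-dimethyloxiran-2-yl]ethyl}oxiran-2-yl)butan-2-yl]-2,3,6,7-tetrahydro-1-benzofuran-4(5H)-one | C[C@]1(CC[C@H]2OC2(C)C)O[C@@H]1CC[C@](C)(O)[C@@H]3CC4=C(O3)[C@H](O)CCC4=O
F3 | step 6 | (6S)-6-hydroxy-3-methoxy-2-[(2Z,6E)-3,7,11-trimethyldodeca-2,6,10-trien-1-yl]cyclohex-2-en-1-one | COC1=C(C/C=C(/C)CC/C=C(\C)CCC=C(C)C)C(=O)[C@@H](O)CC1
F4 | step 6 | (1R)-4-methoxy-2-oxo-3-[(2Z,6E)-3,7,11-trimethyldodeca-2,6,10-trien-1-yl]cyclohex-3-en-1-yl acetate | COC1=C(C/C=C(/C)CC/C=C(\C)CCC=C(C)C)C(=O)[C@H](OC(C)=O)CC1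
F5 | step 5 | 2-[(2Z,6E)-3,7,11-trimethyldodeca-2,6,10-trien-1-yl]cyclohexane-1,3-dione | O=C1CCCC(=O)C1C/C=C(/C)CC/C=C(\C)CCC=C(C)C
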